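Readings and results were generated by integration on assumed constants, noise included.

We read this flask at 4.0 h, and the balance of its reagent bounds what can stand there.

| flask | starting material | reagent in the second phase | protic impurity | remark | time | volume of the second phase over the first |
|---|---|---|---|---|---|---|
| Saturday's | 1.5 M | 1.4 equiv | 0.030 M | run made earlier |  |  |
| Friday's | 1.5 M | 1 equiv | 0.060 M | run made earlier |  |  |
| flask | 1.5 M | 1.00 equiv | 0.0300 M |  | 4.0 h | 1.0 |

| run | time / h | target / % |
|---|---|---|
| Saturday's | 0.417 | 52.7 |
| Saturday's | 0.833 | 82.3 |
| Saturday's | 2.00 | 99.1 |
| Saturday's | 5.00 | 100.7 |
| Friday's | 0.417 | 38.2 |
| Friday's | 0.833 | 61.1 |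
| Friday's | 2.00 | 83.8 |
| Friday's | 5.00 | 94.3 |

(each reading ± 1 percentage point)

- amount of target at 4.0 h, in percent of the starting material charged
- the change that raises the amount of target at 4.0 h, in percent of the starting material charged most ("none" if none brings more than 2 percentage points) (north / south-west / none)
- amount of target at 4.0 h, in percent of the starting material charged, after north

- north: doubling the transfer coefficient of the reagent in the second phase, all else as stated
- south-west: doubling the amount of reagent in the second phase, all else as stated

- in the second phase: reagent in the second phase; everything else is in the first
- charges count per volume of the first phase; a concentration in a rate is the amount of a species over the volume of its own phase; every rate counts per litre of the first phase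
- the earlier runs hold the two phases in the same ratio of volumes as the flask asked about

We take each protic impurity to consume one reagent, so:

ceiling = ([reagent charged] − [protic impurity]) / [starting material charged] = 98.0 %

This ceiling is the most target that the usable reagent can make. With 1.47 M usable against 1.5 M of starting material, the reagent is the limiting reagent in this flask.

Which numbers must we know well? An error of 0.0100 equiv in the reagent charge moves the ceiling by one point, but the impurity must be off by 0.0150 M to do the same. The rate enters through the gap below the ceiling. Friday's run, with ceiling 96.0 %, shows gaps of 12 percentage points at 2.00 h and 1.7 points at 5.00 h, the latter weakly read against a scatter of 1 point. We assume that the flask follows the same gap, and interpolating geometrically to 4.0 h gives: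

gap = 3.3 points, so target = 94.7 %

North leaves the ceiling in place, so by our estimate it has a gap of 3.3 points to win back. South-west lifts the bound to the starting material, offering 5.3 points, so we choose south-west.

The forecast gives 94.3 % (92.8 % to 95.7 %), a little below our 94.7 %, and 95.9 % (94.8 % to 97 %) after north. It also names south-west, with north's gain small “since the tail is chemically limited”.

The flask gives 93.7 %, 94.8 % after north, and south-west, with gains of 1.1 points for north and 6.3 points for south-west.

    reagent in the reaction phase ⇌ reagent in the second phase, rate k1*([reagent in the reaction phase] - [reagent in the second phase]/K1) per volume of the first phase (partition coefficient = 1.30, kL = 6.81 × 10⁻⁴ /s)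
    starting material + reagent in the reaction phase → target (k = 0.00303 /M/s)
    reagent in the reaction phase + protic impurity → quenched reagent (k = 0.0319 /M/s)

In the flask, the step to quenched reagent reached the midpoint of its turnover up to 4.0 h by 0.0880 h, and the protic impurity stood at 0.672 % of its own charge at 0.400 h, when the reaction to target had 40 % of its turnover up to 4.0 h behind it. At 2.00 h, the reagent in the second phase stood at 8.40 % of its own charge and target at 85.9 %, and target reached 98.0 % at 40.0 h, against the ceiling of 98.0 %. The neighbour with 0.60 M of starting material has a ceiling of 95.0 % and holds 86.4 % target at 4.0 h.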